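**Retrosynthetic overview**

1. Target 34 ⇐ desilylation ⇐ threo-selective, catalyst-controlled vinylogous Mukaiyama aldol of enal 29 (C15) with the preformed 4-methyl-2-silyloxyfuran 31 (sets C15 and C5′; the butenolide ring comes intact from 30) ⇐ alkyne 24 by carboalumination/hydroxymethylation (sets 13E).
2. 24 ⇐ lactol 21 by Ohira–Bestmann homologation, with methanolysis of the temporary C18→O6 γ-lactone to unveil the methyl ester and the 6α-hydroxyl.
3. Key disconnection, ring B: C9–C10 bond and C8–O bond by a biomimetic proton-initiated cation–olefin cyclisation of bicyclic lactone aldehyde 17. Enabling feature: ring B carries quaternary C10 and tertiary carbinol C8 on either side of C9 (the imprint of a C10 cation adding to an (E)-C8=C9 alkene with oxygen capture at C8), and the C18 carboxyl on C4 and the C6 oxygen are cis and peri across C5, so a γ-lactone (C4–C18–O–C6–C5) can lock the chair.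
4. 17 ⇐ ring A by ring-closing metathesis (C1=C10) ⇐ trans,trans-lactone 15 by cuprate addition and enolate alkylation of butenolide 11 ⇐ (E)-enal 7 (Johnson–Claisen); the only external source of chirality is C6 (proline-catalysed α-aminoxylation).
5. Ring order: temporary γ-lactone (step 5) → ring A (step 8) → ring B (step 10, the last ring of the skeleton to be closed, together with a temporary lactol ring); the butenolide ring is never closed in the route.

Key step: step 10

Assumption: labdane numbering is used (C18 = ester carbon on C4, C5′ = CH–O of the butenolide); (R)-BINOL is assumed to induce the (15S,5′S) sense in step 16, and the mirror-image ligand would be used if a model reaction on geranial shows the opposite.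

**Route**

Step 1
Reactants: 1 2-(2-bromoethyl)-1,3-dioxolane; 2 methacrolein
Product: 4 1-(1,3-dioxolan-2-yl)-4-methylpent-4-en-3-ol (racemic), via Grignard reagent 3 (not isolated)
Conditions: Mg, THF, 25 °C; then 2, −78 to 0 °C; H2O work-up
Reagents that add atoms: none
Why: Grignard 1,2-addition of the alkylmagnesium reagent to the enal carbonyl; the carbinol centre is racemic and is destroyed in step 2.

Step 2
Reactants: 4 1-(1,3-dioxolan-2-yl)-4-methylpent-4-en-3-ol
Product: 6 ethyl (E)-7-(1,3-dioxolan-2-yl)-4-methylhept-4-enoate, via ketene acetal 5 (not isolated)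
Conditions: MeC(OEt)3, EtCO2H (cat.), 140 °C, EtOH distilled off
Reagents that add atoms: triethyl orthoacetate, CC(OCC)(OCC)OCC
Why: Johnson–Claisen rearrangement through a chair with the carbinol substituent equatorial should give the (E)-trisubstituted C8=C9 alkene; no stereocentre is formed.

Step 3
Reactants: 6 ethyl (E)-7-(1,3-dioxolan-2-yl)-4-methylhept-4-enoate
Product: 7 (E)-7-(1,3-dioxolan-2-yl)-4-methylhept-4-enal
Conditions: i-Bu2AlH, CH2Cl2, −78 °C; aq potassium sodium tartrate
Reagents that add atoms: none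
Why: Partial ester reduction through the aluminium hemiacetal, stable at −78 °C; acetal and alkene are inert.

Step 4
Reactants: 7 (E)-7-(1,3-dioxolan-2-yl)-4-methylhept-4-enal
Product: 9 ethyl (2Z,4S,6E)-9-(1,3-dioxolan-2-yl)-2,6-dimethyl-4-[(phenylamino)oxy]nona-2,6-dienoate, via aminoxy aldehyde 8 (not isolated)
Conditions: D-proline (20 mol %), PhNO, MeCN, −20 °C; then added to ethyl 2-[bis(2,2,2-trifluoroethoxy)phosphoryl]propanoate, KN(SiMe3)2, 18-crown-6, THF, −78 °C
Reagents that add atoms: nitrosobenzene, O=Nc1ccccc1; ethyl 2-[bis(2,2,2-trifluoroethoxy)phosphoryl]propanoate, CCOC(=O)C(C)P(=O)(OCC(F)(F)F)OCC(F)(F)F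
Why: Proline-catalysed α-aminoxylation (enamine attack on the nitroso oxygen, face fixed by the carboxylic acid hydrogen bond; D-proline should give the 6S C–O centre), followed by Still–Gennari olefination, whose kinetic control should give the (Z)-enoate needed for lactonisation.

Step 5
Reactants: 9 ethyl (2Z,4S,6E)-9-(1,3-dioxolan-2-yl)-2,6-dimethyl-4-[(phenylamino)oxy]nona-2,6-dienoate
Product: 11 (5S)-5-[(2E)-5-(1,3-dioxolan-2-yl)-2-methylpent-2-en-1-yl]-3-methylfuran-2(5H)-one, via hydroxy enoate 10 (not isolated)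
Conditions: Cu(OAc)2 (30 mol %), EtOH, rt; then PPTS (cat.), toluene, 60 °C
Reagents that add atoms: none
Why: Copper-catalysed N–O cleavage frees the C6 hydroxyl, which lactonises onto the cis ester to close the temporary γ-lactone as a butenolide; C6 is not touched.

Step 6
Reactants: 11 (5S)-5-[(2E)-5-(1,3-dioxolan-2-yl)-2-methylpent-2-en-1-yl]-3-methylfuran-2(5H)-one
Product: 13 (4S,5S)-5-[(2E)-5-(1,3-dioxolan-2-yl)-2-methylpent-2-en-1-yl]-3-methyl-4-(prop-1-en-2-yl)oxolan-2-one (C3 epimers), via silyl ketene acetal 12 (not isolated)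
Conditions: CH2=C(Me)MgBr, CuBr·SMe2 (20 mol %), Me3SiCl, THF, −78 °C; aq NH4Cl
Reagents that add atoms: isopropenylmagnesium bromide, CC(=C)[Mg]Br
Why: Copper-catalysed conjugate addition to the butenolide anti to the C6 substituent should set C5 (isopropenyl trans to the side chain); the C4 epimer mixture is of no consequence.

Step 7
Reactants: 13 (4S,5S)-5-[(2E)-5-(1,3-dioxolan-2-yl)-2-methylpent-2-en-1-yl]-3-methyl-4-(prop-1-en-2-yl)oxolan-2-one
Product: 15 (3R,4R,5S)-3-(but-3-en-1-yl)-5-[(2E)-5-(1,3-dioxolan-2-yl)-2-methylpent-2-en-1-yl]-3-methyl-4-(prop-1-en-2-yl)oxolan-2-one, via lithium enolate 14 (not isolated)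
Conditions: LiN(i-Pr)2, THF, −78 °C; then 4-iodobut-1-ene, HMPA, −78 to −20 °C
Reagents that add atoms: 4-iodobut-1-ene, C=CCCI
Why: Lactone enolate alkylation in which the electrophile enters anti to the adjacent C5 isopropenyl group, which should set the C4 quaternary centre (butenyl trans to isopropenyl, methyl cis).

Step 8
Reactants: 15 (3R,4R,5S)-3-(but-3-en-1-yl)-5-[(2E)-5-(1,3-dioxolan-2-yl)-2-methylpent-2-en-1-yl]-3-methyl-4-(prop-1-en-2-yl)oxolan-2-one
Product: 16 (3S,3aR,7aR)-3-[(2E)-5-(1,3-dioxolan-2-yl)-2-methylpent-2-en-1-yl]-4,7a-dimethyl-3a,6,7,7a-tetrahydro-2-benzofuran-1(3H)-one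
Conditions: second-generation Grubbs catalyst (H2IMes)(PCy3)Cl2Ru=CHPh (5 mol %), CH2Cl2, 40 °C
Reagents that add atoms: none
Why: Ring-closing metathesis of the monosubstituted and 1,1-disubstituted alkenes closes ring A (trans-fused to the lactone) with the C1=C10 trisubstituted alkene; the hindered side-chain alkene should not compete.

Step 9
Reactants: 16 (3S,3aR,7aR)-3-[(2E)-5-(1,3-dioxolan-2-yl)-2-methylpent-2-en-1-yl]-4,7a-dimethyl-3a,6,7,7a-tetrahydro-2-benzofuran-1(3H)-one
Product: 17 (4E)-6-[(1S,3aR,7aR)-3a,7-dimethyl-3-oxo-1,3,3a,4,5,7a-hexahydro-2-benzofuran-1-yl]-5-methylhex-4-enal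
Conditions: 1 M aq HCl, THF, rt
Reagents that add atoms: water, O
Why: Acid-catalysed acetal hydrolysis; lactone and alkenes are inert to dilute aqueous acid at room temperature.

Step 10
Reactants: 17 (4E)-6-[(1S,3aR,7aR)-3a,7-dimethyl-3-oxo-1,3,3a,4,5,7a-hexahydro-2-benzofuran-1-yl]-5-methylhex-4-enal
Product: 21 8α,13-epoxy-13-hydroxy-14,15,16-trinorlabdan-18,6α-olide (lactol), via C10 cation 18 (not isolated), via C8 cation 19 (not isolated), via oxocarbenium ion 20 (not isolated)
Conditions: TfOH (3 equiv), 2-nitropropane, −78 °C; then aq NaHCO3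
Reagents that add atoms: water, O
Why: Markovnikov protonation of the ring A alkene (H to C1) gives the tertiary C10 cation 18, which is attacked by C9 of the (E)-C8=C9 alkene (6-endo-trig closure of ring B, C9–C10 bond) to give the tertiary C8 cation 19; the aldehyde oxygen, five atoms away, captures C8 in a six-membered closure to give oxocarbenium ion 20, which water turns into lactol 21 on quench. The closest known reaction type is the superacid-mediated cation–olefin cyclisation of monocyclic homofarnesyl-type acids, alcohols and ketones with internal oxygen termination, itself a copy of the labdane cyclase step that closes ring B and oxygenates C8. C10 is controlled by the trans-fused γ-lactone, which fixes the C5–C6 rotamer so that C9 can reach C10 only through a chair that delivers it equatorially (trans-decalin, angular methyl axial); C9 follows from the (E)-alkene in that chair (C11 equatorial, H-9 axial) and C8 from anti addition across the alkene (oxygen equatorial, methyl axial). The step needs initiation at C1=C10 and not at C8=C9, and oxygen capture instead of proton loss: only the C10 cation has a chair path to a new tertiary cation, protonation of the side-chain alkene should be reversible at −78 °C, and the aldehyde oxygen is placed for a six-membered trap.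

Step 11
Reactants: 21 8α,13-epoxy-13-hydroxy-14,15,16-trinorlabdan-18,6α-olide
Product: 24 methyl 6α,8α-dihydroxy-15,16-dinorlabd-13-yn-18-oate, via hydroxy aldehyde 22 (not isolated), via alkynyl lactone 23 (not isolated)
Conditions: dimethyl (1-diazo-2-oxopropyl)phosphonate, K2CO3, MeOH, 0 °C to rt; then NaOMe (cat.), MeOH, rt
Reagents that add atoms: dimethyl (1-diazo-2-oxopropyl)phosphonate, COP(=O)(OC)C(=[N+]=[N-])C(C)=O; methanol, CO
Why: Seyferth–Gilbert homologation with the Ohira–Bestmann reagent on the lactol in equilibrium with its hydroxy aldehyde gives the terminal alkyne, and methoxide should open the peri-fused γ-lactone (relief of the strain of two trans ring fusions at C5) to the C18 methyl ester and the 6α-hydroxyl; no stereocentre is affected.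

Step 12
Reactants: 24 methyl 6α,8α-dihydroxy-15,16-dinorlabd-13-yn-18-oate
Product: 25 methyl 6α,8α-bis(triethylsilyloxy)-15,16-dinorlabd-13-yn-18-oate
Conditions: Et3SiOTf, 2,6-lutidine, CH2Cl2, −78 to 0 °C
Reagents that add atoms: triethylsilyl trifluoromethanesulfonate, CC[Si](CC)(CC)OS(=O)(=O)C(F)(F)F
Why: Silylation of the secondary and the tertiary hydroxyl with the reactive silyl triflate, so that the organoaluminium and titanium steps meet no free hydroxyl.

Step 13
Reactants: 25 methyl 6α,8α-bis(triethylsilyloxy)-15,16-dinorlabd-13-yn-18-oate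
Product: 28 methyl (13E)-15-hydroxy-6α,8α-bis(triethylsilyloxy)labd-13-en-18-oate, via alkenylalane 26 (not isolated), via lithium alanate 27 (not isolated)
Conditions: AlMe3, Cp2ZrCl2 (25 mol %), CH2Cl2, 0 °C to rt; then n-BuLi, THF, −78 °C; (CH2O)n, rt
Reagents that add atoms: trimethylaluminium, C[Al](C)C; paraformaldehyde (as formaldehyde), C=O
Why: Negishi zirconium-catalysed carboalumination adds methyl and aluminium syn across the terminal alkyne with methyl on the internal carbon, and hydroxymethylation of the alanate with retention should fix the 13E alkene; the hindered neopentyl ester should survive.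

Step 14
Reactants: 28 methyl (13E)-15-hydroxy-6α,8α-bis(triethylsilyloxy)labd-13-en-18-oate
Product: 29 methyl (13E)-15-oxo-6α,8α-bis(triethylsilyloxy)labd-13-en-18-oate
Conditions: MnO2, CH2Cl2, rt
Reagents that add atoms: none
Why: Selective allylic oxidation with MnO2 under neutral conditions, which should keep the alkene geometry.

Step 15
Reactants: 30 4-methylfuran-2(5H)-one
Product: 31 4-methyl-2-(trimethylsilyloxy)furan
Conditions: Me3SiOTf, Et3N, Et2O, 0 °C; distilled
Reagents that add atoms: trimethylsilyl trifluoromethanesulfonate, C[Si](C)(C)OS(=O)(=O)C(F)(F)F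
Why: Soft enolisation and O-silylation of the butenolide gives the aromatic 2-silyloxyfuran; the lactone ring stays intact.

Step 16
Reactants: 29 methyl (13E)-15-oxo-6α,8α-bis(triethylsilyloxy)labd-13-en-18-oate; 31 4-methyl-2-(trimethylsilyloxy)furan
Product: 33 methyl (13E,15S)-15-hydroxy-15-[(2S)-3-methyl-5-oxo-2,5-dihydrofuran-2-yl]-6α,8α-bis(triethylsilyloxy)labd-13-en-18-oate, via trimethylsilyl ether 32 (not isolated)
Conditions: (R)-BINOL (20 mol %), Ti(OiPr)4 (20 mol %), Et2O, −20 °C; then aq citric acid, THF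
Reagents that add atoms: none
Why: Vinylogous Mukaiyama aldol reaction in which C5 of the silyloxyfuran adds 1,2 to the titanium-bound enal through an open transition state that favours the threo (15S,5′S) relationship, while the chiral ligand selects the aldehyde face (the remote decalin exerts no control), so both new stereocentres are reagent-set.

Step 17
Reactants: 33 methyl (13E,15S)-15-hydroxy-15-[(2S)-3-methyl-5-oxo-2,5-dihydrofuran-2-yl]-6α,8α-bis(triethylsilyloxy)labd-13-en-18-oate
Product: 34 methyl (13E,15S)-6α,8α,15-trihydroxy-15-[(2S)-3-methyl-5-oxo-2,5-dihydrofuran-2-yl]labd-13-en-18-oate (CNP0104474.1)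
Conditions: HF·pyridine, pyridine, THF, 0 °C to rt
Reagents that add atoms: none
Why: Fluoride-mediated cleavage of both silyl ethers under buffered conditions that the allylic alcohol, the butenolide and the ester should tolerate.

**Compound list**

1 | 2-(2-bromoethyl)-1,3-dioxolane | BrCCC1OCCO1 | starting material
2 | methacrolein | CC(=C)C=O | starting material
3 | [2-(1,3-dioxolan-2-yl)ethyl]magnesium bromide (not isolated) | Br[Mg]CCC1OCCO1 | intermediate
4 | 1-(1,3-dioxolan-2-yl)-4-methylpent-4-en-3-ol (racemic) | CC(=C)C(O)CCC1OCCO1 | intermediate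
5 | mixed ketene acetal of 4 (not isolated) | C=C(OCC)OC(CCC1OCCO1)C(C)=C | intermediate
6 | ethyl (E)-7-(1,3-dioxolan-2-yl)-4-methylhept-4-enoate | CCOC(=O)CC/C(C)=C/CCC1OCCO1 | intermediate
7 | (E)-7-(1,3-dioxolan-2-yl)-4-methylhept-4-enal | O=CCC/C(C)=C/CCC1OCCO1 | intermediate
8 | (2S,4E)-7-(1,3-dioxolan-2-yl)-4-methyl-2-[(phenylamino)oxy]hept-4-enal (not isolated) | O=C[C@@H](ONc1ccccc1)C/C(C)=C/CCC1OCCO1 | intermediate
9 | ethyl (2Z,4S,6E)-9-(1,3-dioxolan-2-yl)-2,6-dimethyl-4-[(phenylamino)oxy]nona-2,6-dienoate | CCOC(=O)/C(C)=C\[C@@H](ONc1ccccc1)C/C(C)=C/CCC1OCCO1 | intermediate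
10 | ethyl (2Z,4S,6E)-9-(1,3-dioxolan-2-yl)-4-hydroxy-2,6-dimethylnona-2,6-dienoate (not isolated) | CCOC(=O)/C(C)=C\[C@@H](O)C/C(C)=C/CCC1OCCO1 | intermediate
11 | (5S)-5-[(2E)-5-(1,3-dioxolan-2-yl)-2-methylpent-2-en-1-yl]-3-methylfuran-2(5H)-one | CC1=C[C@H](C/C(C)=C/CCC2OCCO2)OC1=O | intermediate
12 | trimethylsilyl ketene acetal of 13 (not isolated) | C[Si](C)(C)OC1=C(C)[C@@H](C(C)=C)[C@H](C/C(C)=C/CCC2OCCO2)O1 | intermediate
13 | (4S,5S)-5-[(2E)-5-(1,3-dioxolan-2-yl)-2-methylpent-2-en-1-yl]-3-methyl-4-(prop-1-en-2-yl)oxolan-2-one (C3 epimers) | CC1C(=O)O[C@@H](C/C(C)=C/CCC2OCCO2)[C@@H]1C(C)=C | intermediate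
14 | lithium enolate of 13 (not isolated) | [Li]OC1=C(C)[C@@H](C(C)=C)[C@H](C/C(C)=C/CCC2OCCO2)O1 | intermediate
15 | (3R,4R,5S)-3-(but-3-en-1-yl)-5-[(2E)-5-(1,3-dioxolan-2-yl)-2-methylpent-2-en-1-yl]-3-methyl-4-(prop-1-en-2-yl)oxolan-2-one | C=CCC[C@@]1(C)C(=O)O[C@@H](C/C(C)=C/CCC2OCCO2)[C@@H]1C(C)=C | intermediate
16 | (3S,3aR,7aR)-3-[(2E)-5-(1,3-dioxolan-2-yl)-2-methylpent-2-en-1-yl]-4,7a-dimethyl-3a,6,7,7a-tetrahydro-2-benzofuran-1(3H)-one | CC1=CCC[C@@]2(C)C(=O)O[C@@H](C/C(C)=C/CCC3OCCO3)[C@H]12 | intermediate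
17 | (4E)-6-[(1S,3aR,7aR)-3a,7-dimethyl-3-oxo-1,3,3a,4,5,7a-hexahydro-2-benzofuran-1-yl]-5-methylhex-4-enal | CC1=CCC[C@@]2(C)C(=O)O[C@@H](C/C(C)=C/CCC=O)[C@H]12 | intermediate
18 | tertiary C10 carbocation from 17 (not isolated) | C[C+]1CCC[C@@]2(C)C(=O)O[C@@H](C/C(C)=C/CCC=O)[C@H]12 | intermediate
19 | tertiary C8 carbocation, ring B closed (not isolated) | O=C1[C@]2(C)CCC[C@@]3(C)[C@H]2[C@@H](O1)C[C+](C)[C@@H]3CCC=O | intermediate
20 | cyclic oxocarbenium ion (not isolated) | O=C1[C@]2(C)CCC[C@@]3(C)[C@H]2[C@@H](O1)C[C@@]4(C)[O+]=CCC[C@H]34 | intermediate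
21 | 8α,13-epoxy-13-hydroxy-14,15,16-trinorlabdan-18,6α-olide (lactol, C13 epimers) | O=C1[C@]2(C)CCC[C@@]3(C)[C@H]2[C@@H](O1)C[C@@]4(C)OC(O)CC[C@H]34 | intermediate
22 | 8α-hydroxy-13-oxo-14,15,16-trinorlabdan-18,6α-olide (not isolated) | O=C1[C@]2(C)CCC[C@@]3(C)[C@H]2[C@@H](O1)C[C@@](C)(O)[C@@H]3CCC=O | intermediate
23 | 8α-hydroxy-15,16-dinorlabd-13-yn-18,6α-olide (not isolated) | O=C1[C@]2(C)CCC[C@@]3(C)[C@H]2[C@@H](O1)C[C@@](C)(O)[C@@H]3CCC#C | intermediate
24 | methyl 6α,8α-dihydroxy-15,16-dinorlabd-13-yn-18-oate | COC(=O)[C@]1(C)CCC[C@@]2(C)[C@H]1[C@@H](O)C[C@@](C)(O)[C@@H]2CCC#C | intermediate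
25 | methyl 6α,8α-bis(triethylsilyloxy)-15,16-dinorlabd-13-yn-18-oate | COC(=O)[C@]1(C)CCC[C@@]2(C)[C@H]1[C@@H](O[Si](CC)(CC)CC)C[C@@](C)(O[Si](CC)(CC)CC)[C@@H]2CCC#C | intermediate
26 | (13E)-alkenyl(dimethyl)alane from 25 (not isolated) | COC(=O)[C@]1(C)CCC[C@@]2(C)[C@H]1[C@@H](O[Si](CC)(CC)CC)C[C@@](C)(O[Si](CC)(CC)CC)[C@@H]2CC/C(C)=C/[Al](C)C | intermediate
27 | lithium butyl(alkenyl)dimethylalanate (not isolated) | COC(=O)[C@]1(C)CCC[C@@]2(C)[C@H]1[C@@H](O[Si](CC)(CC)CC)C[C@@](C)(O[Si](CC)(CC)CC)[C@@H]2CC/C(C)=C/[Al-](C)(C)CCCC.[Li+] | intermediate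
28 | methyl (13E)-15-hydroxy-6α,8α-bis(triethylsilyloxy)labd-13-en-18-oate | COC(=O)[C@]1(C)CCC[C@@]2(C)[C@H]1[C@@H](O[Si](CC)(CC)CC)C[C@@](C)(O[Si](CC)(CC)CC)[C@@H]2CC/C(C)=C/CO | intermediate
29 | methyl (13E)-15-oxo-6α,8α-bis(triethylsilyloxy)labd-13-en-18-oate | COC(=O)[C@]1(C)CCC[C@@]2(C)[C@H]1[C@@H](O[Si](CC)(CC)CC)C[C@@](C)(O[Si](CC)(CC)CC)[C@@H]2CC/C(C)=C/C=O | intermediate
30 | 4-methylfuran-2(5H)-one | CC1=CC(=O)OC1 | starting material
31 | 4-methyl-2-(trimethylsilyloxy)furan | Cc1coc(O[Si](C)(C)C)c1 | intermediate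
32 | 15-O-trimethylsilyl ether of 33 (not isolated) | COC(=O)[C@]1(C)CCC[C@@]2(C)[C@H]1[C@@H](O[Si](CC)(CC)CC)C[C@@](C)(O[Si](CC)(CC)CC)[C@@H]2CC/C(C)=C/[C@H](O[Si](C)(C)C)[C@H]1OC(=O)C=C1C | intermediate
33 | methyl (13E,15S)-15-hydroxy-15-[(2S)-3-methyl-5-oxo-2,5-dihydrofuran-2-yl]-6α,8α-bis(triethylsilyloxy)labd-13-en-18-oate | COC(=O)[C@]1(C)CCC[C@@]2(C)[C@H]1[C@@H](O[Si](CC)(CC)CC)C[C@@](C)(O[Si](CC)(CC)CC)[C@@H]2CC/C(C)=C/[C@H](O)[C@H]1OC(=O)C=C1C | intermediate
34 | methyl (13E,15S)-6α,8α,15-trihydroxy-15-[(2S)-3-methyl-5-oxo-2,5-dihydrofuran-2-yl]labd-13-en-18-oate (CNP0104474.1) | COC(=O)[C@]1(C)CCC[C@@]2(C)[C@H]1[C@@H](O)C[C@@](C)(O)[C@@H]2CC/C(C)=C/[C@H](O)[C@H]1OC(=O)C=C1C | target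

**Step count and risks**

Total step count: 17. Longest linear sequence: 16 steps (steps 1–14, 16 and 17; step 15 prepares the silyloxyfuran separately).

Steps most likely to fail:

Step 10. The cationic cascade may derail by protonation of the side-chain C8=C9 alkene, by proton loss from the C8 cation before the aldehyde oxygen arrives, or by acid-induced self-condensation of the aldehyde. The fallback changes the terminating group to a carboxylic acid, the classical internal trap of such cyclisations. It sets out from 17, which is oxidised (NaClO2, NaH2PO4, 2-methylbut-2-ene, t-BuOH/H2O; Pinnick oxidation) to the carboxylic acid F1. F1 is cyclised with TfOH in 2-nitropropane at −78 °C to the bis-lactone F2 (δ-lactone closed on O8). NaOMe in MeOH should open only the strained γ-lactone to give the hydroxy ester δ-lactone F3. i-Bu2AlH at −78 °C should reduce the unhindered δ-lactone, sparing the neopentyl ester, to the lactol ester F4. The Ohira–Bestmann reagent (K2CO3, MeOH) converts F4 into 24, where the route is rejoined.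

Step 16. Face selection on the β,β-disubstituted enal by the chiral titanium catalyst may be poor, or the erythro adduct may compete. The fallback gives up catalyst control. It sets out from 29, which is combined with 31 and BF3·OEt2 in CH2Cl2 at −78 °C; the open transition state of the achiral Lewis acid reaction should still favour threo addition and give 33 together with its (15R,5′R) diastereomer F5. Because the decalin is fixed, the two are diastereomers and are separated by chromatography, if necessary after lipase-catalysed acetylation of one C15 epimer. The route is rejoined at 33.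

Step 11. Transesterification of the lactone may stop at an equilibrium or stay incomplete, leaving the alkynyl lactone. The fallback makes the opening irreversible. It sets out from 23, isolated after the Ohira–Bestmann reaction, which is saponified with LiOH in THF/H2O to the hydroxy acid F6 (handled as its carboxylate and acidified cold). F6 is O-methylated at once with Me3SiCHN2 in MeOH/toluene to give 24, where the route is rejoined.

**Further compounds**

F1 | step 10 | (4E)-6-[(1S,3aR,7aR)-3a,7-dimethyl-3-oxo-1,3,3a,4,5,7a-hexahydro-2-benzofuran-1-yl]-5-methylhex-4-enoic acid | CC1=CCC[C@@]2(C)C(=O)O[C@@H](C/C(C)=C/CCC(=O)O)[C@H]12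
F2 | step 10 | 14,15,16-trinorlabdane-18,6α:13,8α-diolide | O=C1[C@]2(C)CCC[C@@]3(C)[C@H]2[C@@H](O1)C[C@@]4(C)OC(=O)CC[C@H]34
F3 | step 10 | methyl 6α-hydroxy-14,15,16-trinorlabdan-13,8α-olid-18-oate | COC(=O)[C@]1(C)CCC[C@@]2(C)[C@H]1[C@@H](O)C[C@@]3(C)OC(=O)CC[C@H]23
F4 | step 10 | methyl 8α,13-epoxy-6α,13-dihydroxy-14,15,16-trinorlabdan-18-oate (lactol, C13 epimers) | COC(=O)[C@]1(C)CCC[C@@]2(C)[C@H]1[C@@H](O)C[C@@]3(C)OC(O)CC[C@H]23
F5 | step 16 | methyl (13E,15R)-15-hydroxy-15-[(2R)-3-methyl-5-oxo-2,5-dihydrofuran-2-yl]-6α,8α-bis(triethylsilyloxy)labd-13-en-18-oate | COC(=O)[C@]1(C)CCC[C@@]2(C)[C@H]1[C@@H](O[Si](CC)(CC)CC)C[C@@](C)(O[Si](CC)(CC)CC)[C@@H]2CC/C(C)=C/[C@@H](O)[C@@H]1OC(=O)C=C1C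
F6 | step 11 | 6α,8α-dihydroxy-15,16-dinorlabd-13-yn-18-oic acid | OC(=O)[C@]1(C)CCC[C@@]2(C)[C@H]1[C@@H](O)C[C@@](C)(O)[C@@H]2CCC#C
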